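## The problem

Target 11, 2,4,7-tribromo-3-chloro-1H-indole, is a flat, achiral indole in which four of the six substitutable ring carbons carry a halogen. With no stereocenter to set, every difficulty is one of position and of telling bromine from chlorine. The pyrrole ring carries bromine at C2 and chlorine at C3, and since an indole takes electrophiles at C3 before C2, the chlorine has to be in place before the C2 bromine arrives. The benzene ring is brominated at C4 and C7, next to the ring fusion, which electrophilic halogenation of an indole does not reach selectively, so these bromines must be bought on a benzene precursor or put in while the ring is made. The fragile parts are the N–H 2-haloindole unit, sensitive to acid, light and nucleophiles, and the three C–Br bonds, which would not survive zerovalent palladium, organolithium reagents or reducing conditions. The bromines of the target should therefore enter after the last metal-catalysed step, and the C2 bromine last of all. The feature that opens a way is that C4 and C7 lie para to each other and flank the C3a–C7a bond: if that bond is the C4=C5 bond of a pyrrole bearing an ethynyl group on each carbon, closure between the alkyne termini (C5–C6) leaves radical centres exactly at C4 and C7.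

## Retrosynthesis

**C2–Br.** The C2–Br bond of target 11 is cut first and traced to a carboxyl group, through acid 10 and methyl ester 9. A carboxyl at C2 can be exchanged for bromine by ipso attack of electrophilic bromine with loss of CO2. Direct bromination of a C2–H indole would serve equally well at the end. The ester is preferred because it is needed in all earlier steps: it tames the pyrrole, directs its halogenation and keeps the enediyne electron-poor. The forward reaction must deliver bromine to C2 without disturbing the chlorine at C3.

**The benzene ring (key disconnection).** In ester 9 the C5–C6 bond and both C–Br bonds at C4 and C7 are cut together. This leads to methyl 3-chloro-4,5-diethynyl-1H-pyrrole-2-carboxylate 6 and two bromine atoms from two molecules of bromotrichloromethane 7, through the 4,7-didehydroindole diradical 8. Cuts at C3a–C4/C7–C7a (a cycloaddition) or at the pyrrole ring (a dibromoaniline precursor) need either a later dehydrogenation or a crowded tetrasubstituted benzene. The enediyne cut reaches the aromatic oxidation level directly and places bromine only where the radicals are. Precursor 6 is a monocyclic pyrrole with no bromine at all. The forward step must cyclize an enediyne fused to a five-membered ring and capture bromine faster than hydrogen abstraction or chain addition to unreacted alkyne.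

**The two alkynes.** Enediyne 6 is traced to the bis-silylated, N-Boc-protected diyne 5, and the two C(sp2)–C(sp) bonds of 5 to dibromide 3 and trimethylsilylacetylene 4 by twofold Sonogashira coupling. The N-Boc group is added for the coupling only: a free pyrrole N–H forms an electron-rich pyrrolide under amine base, which slows oxidative addition and invites hydrodebromination. It costs one step going in and none coming out, because the carbonate–methanol treatment that removes the silyl groups also cleaves an acyl pyrrole. A methyl ester is chosen so that this methanolysis cannot scramble the ester.

**The pyrrole halogens.** Carbamate 3 comes from methyl 4,5-dibromo-3-chloro-1H-pyrrole-2-carboxylate 2, and the two C–Br bonds of 2 are cut to give methyl 3-chloro-1H-pyrrole-2-carboxylate 1. The opposite order, chlorinating a 4,5-dibromopyrrole ester at the deactivated C3, risks ipso attack at the bromine-bearing C5 and halogen scrambling. Bromination of 1 meets only the two free, naturally reactive positions C4 and C5.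

## Roads not taken

Alternative 1: The cut is the N1–C2 bond, with the C2 bromine carried in as one bromine of a gem-dibromoalkene. In the forward sense 2-amino-3,6-dibromobenzaldehyde A1 would be N-mesylated and dibromo-olefinated to N-[3,6-dibromo-2-(2,2-dibromoethenyl)phenyl]methanesulfonamide A2. Under Cs2CO3 or Bu4NF the sulfonamide anion of A2 displaces one vinylic bromide and closes the five-membered ring to 2,4,7-tribromo-1-(methylsulfonyl)-1H-indole A3. Desulfonylation of A3 to 2,4,7-tribromo-1H-indole A4 and chlorination at C3 would finish. Its merits are that base-mediated closure of ortho-(dibromovinyl) sulfonanilides to 2-bromoindoles is an established reaction type, that all three bromines are placed without ambiguity, and that no step is speculative. Its weak points lie at both ends. A1 is a 1,2,3,4-tetrasubstituted benzene that needs its own multistep preparation. The sulfonyl group of A3 must be removed by nucleophiles that can also attack C2. A4, a free 2-bromoindole with an open C3, is the least stable intermediate one could pass through. In reliability this road is better than the chosen plan, whose key step is untested. The chosen plan sets against it a stock pyrrole in which C2 and C3 are already differentiated, no deprotection on a 2-bromoindole, and both benzo bromines installed together with the ring.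

Alternative 2: Three bonds are cut at once (C3a–C7a, C4–C5, C6–C7). The tethered dibromodiyne N-(bromoethynyl)-N-(4-bromobut-3-yn-1-yl)-4-methylbenzenesulfonamide A5 and acetylene A6 would undergo [2+2+2] cycloaddition under Cp*RuCl(cod). The three-atom tether closes the five-membered ring as the benzene ring forms, giving 4,7-dibromo-1-(4-methylbenzenesulfonyl)-2,3-dihydro-1H-indole A7. The merits are two rings in one catalytic step and bromines fixed by the alkyne termini. Cyclotrimerization of haloalkynes with this ruthenium complex is a known reaction type, so the key step is better founded than a bromine-trapped Bergman reaction. The weak points are these. A5 contains a bromoynamide, a sensitive function that takes several steps to make. Gaseous A6 must outcompete self-trimerization of A5. A7 is an N-tosylindoline, so desulfonylation and dehydrogenation to 4,7-dibromo-1H-indole A8 and two separate halogenations at C3 and C2 must follow. The sequence is longer and none of the pyrrole substituents arrives with the ring. The chosen plan has the simpler precursor and has C2 and C3 settled before the key step, but it concedes the better precedent of the metal-catalysed cycloaddition.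

Alternative 3: The cut is C3a–C4 and C7–C7a. 2,5-Dibromothiophene 1,1-dioxide A9 acts as an electron-poor diene toward the enecarbamate tert-butyl 2,3-dihydro-1H-pyrrole-1-carboxylate A10. Inverse-demand Diels–Alder addition and cheletropic loss of SO2 would give racemic cis-fused tert-butyl 4,7-dibromo-2,3,3a,7a-tetrahydro-1H-indole-1-carboxylate A11. The road is convergent, uses two simple partners in a known cycloaddition–extrusion sequence, and puts bromine at C4 and C7 by construction. Its weak points are these. A9 needs a powerful oxidant for its preparation and dimerizes easily, so A10 must intercept it quickly. A11 carries four hydrogens more than an indole. Its dehydrogenation to tert-butyl 4,7-dibromo-1H-indole-1-carboxylate A12 competes with hydrogen shift and loss of HBr, which would discard one of the bromines the step was meant to place. The two stereocenters of A11 are made only to be destroyed. After A12 the Boc group must be removed to reach the indole A8 of alternative 2, and C3 and C2 must still be halogenated. The cycloaddition is better precedented than the chosen key step, a real point in its favour. The chosen plan delivers the aromatic ring and both C–Br bonds directly, with no later dehydrogenation in which bromine can be lost, and has a shorter endgame.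

Key step: step 5

Remark on the chemistry: methyl 3-chloro-1H-pyrrole-2-carboxylate 1 is taken to be a catalogue building block; the target is achiral, so no stereochemical assumption is needed.

## Route

Step 1
Reactants: 1 methyl 3-chloro-1H-pyrrole-2-carboxylate
Product: 2 methyl 4,5-dibromo-3-chloro-1H-pyrrole-2-carboxylate
Conditions: NBS (2.1 equiv), DMF, 0 °C to rt, dark
Reagents that add atoms: N-bromosuccinimide, O=C1CCC(=O)N1Br
Why: Electrophilic aromatic bromination; C4 and C5 are the normal sites of attack in a pyrrole-2-carboxylate and here the only free ones, so no regiochemical question arises. Having chlorine in place first avoids a later chlorination that could displace bromine by ipso attack.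

Step 2
Reactants: 2 methyl 4,5-dibromo-3-chloro-1H-pyrrole-2-carboxylate
Product: 3 1-tert-butyl 2-methyl 4,5-dibromo-3-chloro-1H-pyrrole-1,2-dicarboxylate
Conditions: Boc2O (1.3 equiv), DMAP (0.1 equiv), MeCN, rt
Reagents that add atoms: di-tert-butyl dicarbonate, CC(C)(C)OC(=O)OC(=O)OC(C)(C)C
Why: DMAP-catalysed N-acylation of the acidic pyrrole N–H. The carbamate prevents pyrrolide formation under the amine base of the coupling and makes both C–Br bonds more ready for oxidative addition.

Step 3
Reactants: 3 1-tert-butyl 2-methyl 4,5-dibromo-3-chloro-1H-pyrrole-1,2-dicarboxylate; 4 trimethylsilylacetylene
Product: 5 1-tert-butyl 2-methyl 3-chloro-4,5-bis[(trimethylsilyl)ethynyl]-1H-pyrrole-1,2-dicarboxylate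
Conditions: 4 (3.5 equiv), Pd(PPh3)2Cl2 (5 mol %), CuI (10 mol %), Et3N, DMF, 70 °C, sealed tube
Reagents that add atoms: none
Why: Twofold Sonogashira coupling; zerovalent palladium should insert first into C5–Br next to nitrogen and then into C4–Br, both activated by carbamate and ester, while C3–Cl is inert to a triphenylphosphine-ligated catalyst at this temperature. The silyl caps suppress alkyne homocoupling.

Step 4
Reactants: 5 1-tert-butyl 2-methyl 3-chloro-4,5-bis[(trimethylsilyl)ethynyl]-1H-pyrrole-1,2-dicarboxylate
Product: 6 methyl 3-chloro-4,5-diethynyl-1H-pyrrole-2-carboxylate
Conditions: K2CO3, MeOH–THF, 0 °C to rt; aq. NH4Cl; used promptly, kept cold and dark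
Reagents that add atoms: none
Why: Methoxide-mediated protodesilylation of both alkynylsilanes and, in the same pot, methanolysis of the N-Boc group, which is an activated acyl pyrrole and leaves as a stabilized pyrrolide. The methyl ester is degenerate toward methoxide.

Step 5
Reactants: 6 methyl 3-chloro-4,5-diethynyl-1H-pyrrole-2-carboxylate; 7 bromotrichloromethane
Product: 9 methyl 4,7-dibromo-3-chloro-1H-indole-2-carboxylate, via 4,7-didehydroindole diradical 8 (not isolated)
Conditions: 6 (ca. 1 mM) in degassed BrCCl3 (7, solvent, 2 equiv consumed), sealed heavy-walled tube, dark, 200 °C until 6 is consumed
Reagents that add atoms: bromotrichloromethane, BrC(Cl)(Cl)Cl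
Why: Proposed new method: the pyrrole C4=C5 bond and its two ethynyl groups make up a hexa-1,5-diyn-3-ene, which on heating should undergo Bergman cycloaromatization, the two terminal alkyne carbons joining (C5–C6 of the indole) to close the six-membered ring as the singlet 4,7-didehydroindole diradical 8. Each of the two sigma radicals then abstracts a bromine atom from a separate solvent molecule, so two molecules of BrCCl3 are consumed per molecule of 6 and the two trichloromethyl radicals left behind end as hexachloroethane; at about 10 M the solvent should reach the radicals long before the only hydrogen donor present, the N–H of a second substrate molecule at about 1 mM. The closest known reaction type is the thermal Bergman cyclization of the parent and of arene- and heteroarene-fused enediynes with trapping by 1,4-cyclohexadiene, together with the capture of para-benzyne by tetrachloromethane to give a para-dichloroarene; bromine transfer from BrCCl3 to an aryl radical is faster than chlorine transfer. The ring closes in the C1–C6 mode of the enediyne onto the existing pyrrole edge, which unsubstituted alkyne termini favour over C1–C5 closure, so bromine can enter only at the former internal alkyne carbons C4 and C7, and no stereocenter is formed. The selectivity to be won is chemoselectivity, because trichloromethyl radicals can add to the terminal alkynes of unreacted 6 in a Kharasch-type chain; this bimolecular loss is held down by high dilution and by a hot, short reaction, since the unimolecular cyclization has much the higher activation energy. The substrate helps: all four pyrrole carbons are substituted, so radical substitution on the heterocycle is blocked, and ester and chlorine make the ring electron-poor enough to stand the heat and to slow attack by the electrophilic trichloromethyl radical. Fusion to a five-membered ring widens the gap between the alkyne termini, which is why about 200 °C is planned.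

Step 6
Reactants: 9 methyl 4,7-dibromo-3-chloro-1H-indole-2-carboxylate
Product: 10 4,7-dibromo-3-chloro-1H-indole-2-carboxylic acid
Conditions: LiOH·H2O (3 equiv), THF–MeOH–H2O, 50 °C; then aq. HCl to pH 2
Reagents that add atoms: lithium hydroxide, [Li+].[OH-]
Why: Saponification of the methyl ester; the aryl bromides and the 3-chloroindole are inert to hydroxide at this temperature.

Step 7
Reactants: 10 4,7-dibromo-3-chloro-1H-indole-2-carboxylic acid
Product: 11 2,4,7-tribromo-3-chloro-1H-indole
Conditions: NBS (1.0 equiv), dry DMF, 0 °C to rt, dark
Reagents that add atoms: N-bromosuccinimide, O=C1CCC(=O)N1Br
Why: Hunsdiecker-type ipso-bromodecarboxylation, a known reaction of pyrrole- and indole-carboxylic acids with N-halosuccinimides: electrophilic bromine attacks the carboxyl-bearing C2 (directly or after a 1,2-shift from C3) and loss of CO2 restores the aromatic ring. C2 is the only position still open to an electrophile, since C3 bears chlorine and the dibromobenzene ring is deactivated.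

## Compound list

1 | methyl 3-chloro-1H-pyrrole-2-carboxylate | COC(=O)c1[nH]ccc1Cl | starting material
2 | methyl 4,5-dibromo-3-chloro-1H-pyrrole-2-carboxylate | COC(=O)c1[nH]c(Br)c(Br)c1Cl | intermediate
3 | 1-tert-butyl 2-methyl 4,5-dibromo-3-chloro-1H-pyrrole-1,2-dicarboxylate | COC(=O)c1c(Cl)c(Br)c(Br)n1C(=O)OC(C)(C)C | intermediate
4 | trimethylsilylacetylene | C#C[Si](C)(C)C | starting material
5 | 1-tert-butyl 2-methyl 3-chloro-4,5-bis[(trimethylsilyl)ethynyl]-1H-pyrrole-1,2-dicarboxylate | COC(=O)c1c(Cl)c(C#C[Si](C)(C)C)c(C#C[Si](C)(C)C)n1C(=O)OC(C)(C)C | intermediate
6 | methyl 3-chloro-4,5-diethynyl-1H-pyrrole-2-carboxylate | COC(=O)c1[nH]c(C#C)c(C#C)c1Cl | intermediate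
7 | bromotrichloromethane | BrC(Cl)(Cl)Cl | starting material
8 | methyl 3-chloro-4,7-didehydro-1H-indole-2-carboxylate (para-benzyne diradical, not isolated) | COC(=O)c1[nH]c2[c]cc[c]c2c1Cl | intermediate
9 | methyl 4,7-dibromo-3-chloro-1H-indole-2-carboxylate | COC(=O)c1[nH]c2c(Br)ccc(Br)c2c1Cl | intermediate
10 | 4,7-dibromo-3-chloro-1H-indole-2-carboxylic acid | OC(=O)c1[nH]c2c(Br)ccc(Br)c2c1Cl | intermediate
11 | 2,4,7-tribromo-3-chloro-1H-indole | Clc1c(Br)[nH]c2c(Br)ccc(Br)c12 | target

Total step count: 7. Longest linear sequence: 7 steps (1 to 11).

## Least certain steps

**Step 5 (key step, proposed new method).**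
- What may go wrong: radical-chain addition of BrCCl3 across the terminal alkynes of unreacted 6, started by the trichloromethyl radicals that the reaction itself releases or by thermal homolysis of the solvent, can consume the enediyne faster than it cyclizes. The cyclization of this five-ring-fused enediyne may also need a temperature at which the diyne oligomerizes.
- Fallback (known chemistry): no established reaction turns a 1,2-diethynylarene into a para-dibromoarene, so the fallback sets out from no numbered compound of the route. It leaves the pyrrole series, starts from commercial 2,5-dibromobenzaldehyde and comes back to the route at compound 9. Condensation with methyl azidoacetate (NaOMe, MeOH, −10 °C) should give methyl (2Z)-2-azido-3-(2,5-dibromophenyl)prop-2-enoate F1. Hemetsberger–Knittel thermolysis in refluxing xylene, with nitrene insertion into the only free ortho C–H, should give methyl 4,7-dibromo-1H-indole-2-carboxylate F2. Chlorination at C3 with N-chlorosuccinimide in DMF then gives compound 9, from which steps 6 and 7 follow unchanged.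

**Step 3.**
- What may go wrong: stalling after the first coupling, because oxidative addition into the C4–Br bond (beta position, flanked by chlorine and the new alkyne) is slow. Hydrodebromination and premature loss of the Boc group can accompany it.
- Fallback: it sets out from compound 1 and comes back at compound 5. Iodination with N-iodosuccinimide (2.2 equiv, DMF) should give methyl 3-chloro-4,5-diiodo-1H-pyrrole-2-carboxylate F3. Boc protection as in step 2 gives 1-tert-butyl 2-methyl 3-chloro-4,5-diiodo-1H-pyrrole-1,2-dicarboxylate F4. Twofold Sonogashira coupling of the far more reactive diiodide with 4 at room temperature then gives compound 5.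

**Step 7.**
- What may go wrong: electrophilic bromine may attack the chlorine-bearing C3 instead of C2, leading to halogen exchange or, with traces of water, to over-oxidation of the indole. Ipso attack on the strongly deactivated ring may also be sluggish.
- Fallback: it sets out from acid 10 and comes back at target 11. Protodecarboxylation (Ag2CO3 cat., AcOH, DMSO, 120 °C) should give 4,7-dibromo-3-chloro-1H-indole F5. Ordinary electrophilic bromination at the free C2 (NBS, 1 equiv, CH2Cl2, 0 °C), where the sigma complex needs only to lose a proton, then gives 11.

## Further compounds

F1 | step 5 | methyl (2Z)-2-azido-3-(2,5-dibromophenyl)prop-2-enoate | COC(=O)/C(N=[N+]=[N-])=C/c1cc(Br)ccc1Br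
F2 | step 5 | methyl 4,7-dibromo-1H-indole-2-carboxylate | COC(=O)c1cc2c(Br)ccc(Br)c2[nH]1
F3 | step 3 | methyl 3-chloro-4,5-diiodo-1H-pyrrole-2-carboxylate | COC(=O)c1[nH]c(I)c(I)c1Cl
F4 | step 3 | 1-tert-butyl 2-methyl 3-chloro-4,5-diiodo-1H-pyrrole-1,2-dicarboxylate | COC(=O)c1c(Cl)c(I)c(I)n1C(=O)OC(C)(C)C
F5 | step 7 | 4,7-dibromo-3-chloro-1H-indole | Clc1c[nH]c2c(Br)ccc(Br)c12
A1 | alternative 1 | 2-amino-3,6-dibromobenzaldehyde | O=Cc1c(N)c(Br)ccc1Br
A2 | alternative 1 | N-[3,6-dibromo-2-(2,2-dibromoethenyl)phenyl]methanesulfonamide | CS(=O)(=O)Nc1c(Br)ccc(Br)c1C=C(Br)Br
A3 | alternative 1 | 2,4,7-tribromo-1-(methylsulfonyl)-1H-indole | CS(=O)(=O)n1c(Br)cc2c(Br)ccc(Br)c21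
A4 | alternative 1 | 2,4,7-tribromo-1H-indole | Brc1cc2c(Br)ccc(Br)c2[nH]1
A5 | alternative 2 | N-(bromoethynyl)-N-(4-bromobut-3-yn-1-yl)-4-methylbenzenesulfonamide | Cc1ccc(cc1)S(=O)(=O)N(C#CBr)CCC#CBr
A6 | alternative 2 | acetylene | C#C
A7 | alternative 2 | 4,7-dibromo-1-(4-methylbenzenesulfonyl)-2,3-dihydro-1H-indole | Cc1ccc(cc1)S(=O)(=O)N1CCc2c(Br)ccc(Br)c21
A8 | alternative 2 | 4,7-dibromo-1H-indole | Brc1ccc(Br)c2[nH]ccc12
A9 | alternative 3 | 2,5-dibromothiophene 1,1-dioxide | O=S1(=O)C(Br)=CC=C1Br
A10 | alternative 3 | tert-butyl 2,3-dihydro-1H-pyrrole-1-carboxylate | CC(C)(C)OC(=O)N1CCC=C1
A11 | alternative 3 | racemic cis-fused tert-butyl 4,7-dibromo-2,3,3a,7a-tetrahydro-1H-indole-1-carboxylate | CC(C)(C)OC(=O)N1CC[C@H]2C(Br)=CC=C(Br)[C@@H]12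
A12 | alternative 3 | tert-butyl 4,7-dibromo-1H-indole-1-carboxylate | CC(C)(C)OC(=O)n1ccc2c(Br)ccc(Br)c21
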